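**Retrosynthetic overview**

1. The bridge bond between the methylene carbon on C6 of the chromene ring and C2 of the cyclohexadienone ring is cut. This gives chromene 11, in which the bridge carbon is still a plain methyl group, and (S)-dienone 5; they are joined in the last step by a dehydrogenative o-quinone methide coupling.
2. Enabling feature: the bridge carbon sits on C6 of the benzene ring of the chromene, between the C5 and C7 hydroxyls, so two-electron oxidation of the methyl group gives an o-quinone methide. C2 of the dienone ring is the only CH of that ring, between the C1 carbonyl and the C3 enol carbon, and is a soft carbon nucleophile.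
3. Both halves come from one monomer, 3-methylphlorisobutyrophenone 3, made by Friedel–Crafts acylation of 2-methylphloroglucinol.
4. Ring order: the benzene rings are bought; the cyclohexadienone ring arises by dearomatising asymmetric prenylation of 3, which sets the only stereocentre; the pyran ring is closed by condensation/oxa-6π electrocyclisation with the para hydroxyl masked; then the union.

Key step: step 6

Assumption 1: 5 and 13 are drawn as the enolised triketone tautomer shown, and the descriptor (S) refers to that drawing.
Assumption 2: the sense of induction of the ligand in step 2 cannot be predicted with certainty for this phenolate; the (R,R)-ligand is written, and its mirror image would be used if it proves to deliver the (R)-dienone.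

**Step 1**
Reactants: 1 2-methylphloroglucinol (2-methylbenzene-1,3,5-triol); 2 isobutyryl chloride
Product: 3 1-(2,4,6-trihydroxy-3-methylphenyl)-2-methylpropan-1-one
Conditions: AlCl3 (3 equiv), PhNO2–CH2Cl2, 0 °C to 60 °C; then ice/aq. HCl
Reagents that add atoms: isobutyryl chloride, CC(C)C(=O)Cl
Why: Friedel–Crafts acylation; the mirror-symmetric triol has two equivalent free ring positions, so mono-acylation can give only 3, and the chelated acyl group deactivates the ring against a second acylation.

**Step 2**
Reactants: 3 1-(2,4,6-trihydroxy-3-methylphenyl)-2-methylpropan-1-one; 4 tert-butyl 2-methylbut-3-en-2-yl carbonate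
Product: 5 (4S)-3,5-dihydroxy-4-methyl-4-(3-methylbut-2-en-1-yl)-2-(2-methylpropanoyl)cyclohexa-2,5-dien-1-one
Conditions: Pd2(dba)3·CHCl3 (2.5 mol %), (1R,2R)-N,N′-bis[2-(diphenylphosphanyl)benzoyl]cyclohexane-1,2-diamine (DACH-phenyl ligand, 7.5 mol %), degassed THF, 0 °C to rt, 1.0 equiv of 4
Reagents that add atoms: tert-butyl 2-methylbut-3-en-2-yl carbonate, CC(C)(C)OC(=O)OC(C)(C)C=C
Why: Pd-catalysed asymmetric allylic alkylation (Tsuji–Trost reaction) run as an alkylative dearomatisation: the carbonate ionises with loss of CO2 to a 1,1-dimethylallyl palladium complex and tert-butoxide, the phenolate attacks the unsubstituted allyl terminus (linear prenyl) through its methyl-bearing carbon, the site of geminal alkylation known from the preparation of acylfilicinic acids, and the chiral diphosphine pocket selects one enantiotopic face of the flat phenolate, which sets the quaternary stereocentre.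

**Step 3**
Reactants: 3 1-(2,4,6-trihydroxy-3-methylphenyl)-2-methylpropan-1-one; 6 chloromethyl methyl ether
Product: 7 1-[2,6-dihydroxy-4-(methoxymethoxy)-3-methylphenyl]-2-methylpropan-1-one
Conditions: MOMCl (1.05 equiv), iPr2NEt (1.1 equiv), CH2Cl2, 0 °C
Reagents that add atoms: chloromethyl methyl ether, COCCl
Why: Williamson-type O-alkylation (MOM ether formation); the hydroxyl para to the acyl group is the most acidic and the only one not hydrogen-bonded to the carbonyl, so one equivalent of reagent should mask it selectively, and this mask later forces the pyran oxygen onto the position next to the acyl group.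

**Step 4**
Reactants: 7 1-[2,6-dihydroxy-4-(methoxymethoxy)-3-methylphenyl]-2-methylpropan-1-one; 8 3-methylbut-2-enal
Product: 10 1-[7-hydroxy-5-(methoxymethoxy)-2,2,6-trimethyl-2H-chromen-8-yl]-2-methylpropan-1-one, via 1-oxatriene 9 (not isolated)
Conditions: 3-methylbut-2-enal (2 equiv), ethylenediammonium diacetate (20 mol %), toluene, 110 °C
Reagents that add atoms: 3-methylbut-2-enal, CC(C)=CC=O
Why: Knoevenagel-type condensation of the enal at the only free ring carbon gives 1-oxatriene 9, which closes by oxa-6π electrocyclisation; with the para oxygen masked, only the oxygen ortho to the acyl group can close the pyran ring, and no stereocentre is formed.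

**Step 5**
Reactants: 10 1-[7-hydroxy-5-(methoxymethoxy)-2,2,6-trimethyl-2H-chromen-8-yl]-2-methylpropan-1-one
Product: 11 1-(5,7-dihydroxy-2,2,6-trimethyl-2H-chromen-8-yl)-2-methylpropan-1-one
Conditions: 3 M aq. HCl, MeOH, 40 °C
Reagents that add atoms: none
Why: Acid-catalysed acetal exchange (MOM ether cleavage) to dimethoxymethane; the 2,2-dimethylchromene and the aryl ketone should tolerate dilute methanolic HCl, and 11 has no free ring position at which the released formaldehyde acetal could react.

**Step 6**
Reactants: 11 1-(5,7-dihydroxy-2,2,6-trimethyl-2H-chromen-8-yl)-2-methylpropan-1-one; 5 (4S)-3,5-dihydroxy-4-methyl-4-(3-methylbut-2-en-1-yl)-2-(2-methylpropanoyl)cyclohexa-2,5-dien-1-one (1.3 equiv)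
Product: 13 CNP0301804.1 (4S)-2-{[5,7-dihydroxy-2,2-dimethyl-8-(2-methylpropanoyl)-2H-chromen-6-yl]methyl}-3,5-dihydroxy-4-methyl-4-(3-methylbut-2-en-1-yl)-6-(2-methylpropanoyl)cyclohexa-2,5-dien-1-one, via o-quinone methide 12 (not isolated)
Conditions: DDQ (1.0 equiv, slow addition to the premixed partners), MeNO2–CH2Cl2, −20 °C to 0 °C; pH 7 buffer work-up
Reagents that add atoms: none
Why: DDQ should form a charge-transfer complex with the electron-rich chromenediol 11 and abstract hydride from the C6 methyl group, and loss of a phenolic proton from C5–OH or C7–OH then gives o-quinone methide 12; the enol of 5 adds through its only CH ring carbon (between the C1 carbonyl and the C5 enol carbon) to the exocyclic methylene in a Michael addition, and tautomerisation restores the benzene ring. The closest known reaction type is the DDQ oxidation of C-methylated acylphloroglucinols to o-quinone methides, combined with the o-quinone methide Michael addition of cyclic β-triketones that is the standard way to methylene-bridged acylphloroglucinol dimers. The step closes no ring and creates no stereocentre; the quaternary centre of 5 bears no hydrogen, lies two atoms from the new bond and is carried through unchanged. The step needs oxidation of 11 in preference to 5, cross-coupling in preference to homo-coupling, and C- in preference to O-alkylation. The substrates secure this: only 11 has a benzylic methyl group flanked by phenolic hydroxyls, 5 is an electron-poor vinylogous acid without such a position, 11 has no free ring carbon and cannot act as the nucleophile, and 5 has exactly one nucleophilic carbon. O-alkylation is reversible, whereas C-alkylation is driven by rearomatisation.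

**Compound list**

1 | 2-methylphloroglucinol (2-methylbenzene-1,3,5-triol) | Cc1c(O)cc(O)cc1O | starting material
2 | isobutyryl chloride | CC(C)C(=O)Cl | starting material
3 | 1-(2,4,6-trihydroxy-3-methylphenyl)-2-methylpropan-1-one | CC(C)C(=O)c1c(O)c(C)c(O)cc1O | intermediate
4 | tert-butyl 2-methylbut-3-en-2-yl carbonate | CC(C)(C)OC(=O)OC(C)(C)C=C | starting material
5 | (4S)-3,5-dihydroxy-4-methyl-4-(3-methylbut-2-en-1-yl)-2-(2-methylpropanoyl)cyclohexa-2,5-dien-1-one | CC(C)=CC[C@@]1(C)C(O)=CC(=O)C(C(=O)C(C)C)=C1O | intermediate
6 | chloromethyl methyl ether | COCCl | starting material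
7 | 1-[2,6-dihydroxy-4-(methoxymethoxy)-3-methylphenyl]-2-methylpropan-1-one | CC(C)C(=O)c1c(O)c(C)c(OCOC)cc1O | intermediate
8 | 3-methylbut-2-enal | CC(C)=CC=O | starting material
9 | 3-hydroxy-5-(methoxymethoxy)-4-methyl-6-(3-methylbut-2-en-1-ylidene)-2-(2-methylpropanoyl)cyclohexa-2,4-dien-1-one (1-oxatriene, not isolated) | CC(C)C(=O)C1=C(O)C(C)=C(OCOC)C(=CC=C(C)C)C1=O | intermediate
10 | 1-[7-hydroxy-5-(methoxymethoxy)-2,2,6-trimethyl-2H-chromen-8-yl]-2-methylpropan-1-one | CC(C)C(=O)c1c(O)c(C)c(OCOC)c2C=CC(C)(C)Oc12 | intermediate
11 | 1-(5,7-dihydroxy-2,2,6-trimethyl-2H-chromen-8-yl)-2-methylpropan-1-one | CC(C)C(=O)c1c(O)c(C)c(O)c2C=CC(C)(C)Oc12 | intermediate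
12 | 7-hydroxy-2,2-dimethyl-6-methylidene-8-(2-methylpropanoyl)-2H-chromen-5(6H)-one (o-quinone methide, not isolated) | CC(C)C(=O)C1=C(O)C(=C)C(=O)C2=C1OC(C)(C)C=C2 | intermediate
13 | CNP0301804.1, (4S)-2-{[5,7-dihydroxy-2,2-dimethyl-8-(2-methylpropanoyl)-2H-chromen-6-yl]methyl}-3,5-dihydroxy-4-methyl-4-(3-methylbut-2-en-1-yl)-6-(2-methylpropanoyl)cyclohexa-2,5-dien-1-one | CC(C)=CC[C@@]1(C)C(O)=C(Cc2c(O)c3c(c(C(=O)C(C)C)c2O)OC(C)(C)C=C3)C(=O)C(C(=O)C(C)C)=C1O | target

**Totals**

Total step count: 6.
Longest linear sequence: 5 steps (1 → 3 → 7 → 10 → 11 → 13); step 2 is the one-step branch to 5.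

**Steps most likely to fail**

Step 6. The oxidant may not stop after the first hydride abstraction. The new bridge methylene is doubly activated and could be oxidised again, followed by cyclisation, and the triketone partner or the o-quinone methide could be consumed by DDQ or its hydroquinone. Fallback: oxidation and coupling are separated. Starting from 11, oxidation with DDQ in CH2Cl2–MeOH in the absence of the partner should trap the o-quinone methide with methanol as the storable benzylic ether 1-[5,7-dihydroxy-6-(methoxymethyl)-2,2-dimethyl-2H-chromen-8-yl]-2-methylpropan-1-one F1. Heating F1 with 5 in toluene at about 90 °C with a little NaOAc should expel methanol, regenerate 12 under non-oxidative conditions and return to the route at 13.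

Step 2. Three things may go wrong: alkylation at the unsubstituted ring carbon (the rearomatising pathway) or at oxygen instead of at the methyl-bearing carbon; a second prenylation of the product; and weak facial discrimination or erosion by reversible ionisation of the new C–C bond. Fallback: starting from 3, base-mediated alkylation with prenyl bromide and NaOMe in MeOH at 0 °C should give racemic 3,5-dihydroxy-4-methyl-4-(3-methylbut-2-en-1-yl)-2-(2-methylpropanoyl)cyclohexa-2,5-dien-1-one F2. As a vinylogous acid it can be separated from aromatic by-products by bicarbonate extraction. Classical resolution follows: crystallisation of the 1:1 salt of the (S)-dienone F3, formed with 1-phenylethylamine of the appropriate hand, and liberation with dilute acid returns to the route at 5.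

Step 4. Condensation at a ring carbon flanked by a hydrogen-bonded hydroxyl and the acetal may be slow, and thermal loss of the acetal would open the way to ring closure on the wrong oxygen. Fallback: the ring oxygen is attached first and the C–C bond is made by rearrangement. Starting from 7, O-alkylation of the less hindered ortho hydroxyl with 3-chloro-3-methylbut-1-yne (K2CO3, KI, acetone, 50 °C) should give the aryl propargyl ether 1-[2-hydroxy-4-(methoxymethoxy)-3-methyl-6-(2-methylbut-3-yn-2-yloxy)phenyl]-2-methylpropan-1-one F4. Heating F4 in xylene at 140 °C should trigger aromatic Claisen rearrangement to the only free ortho carbon, 1,5-hydrogen shift and oxa-6π electrocyclisation, returning to the route at 10.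

**Further compounds**

F1 | step 6 | 1-[5,7-dihydroxy-6-(methoxymethyl)-2,2-dimethyl-2H-chromen-8-yl]-2-methylpropan-1-one | CC(C)C(=O)c1c(O)c(COC)c(O)c2C=CC(C)(C)Oc12
F2 | step 2 | racemic 3,5-dihydroxy-4-methyl-4-(3-methylbut-2-en-1-yl)-2-(2-methylpropanoyl)cyclohexa-2,5-dien-1-one | CC(C)=CCC1(C)C(O)=CC(=O)C(C(=O)C(C)C)=C1O
F3 | step 2 | 1:1 salt of the (S)-dienone with 1-phenylethylamine (one enantiomer of the amine, drawn without its configuration) | CC(C)=CC[C@@]1(C)C(O)=CC(=O)C(C(=O)C(C)C)=C1O.CC(N)c1ccccc1
F4 | step 4 | 1-[2-hydroxy-4-(methoxymethoxy)-3-methyl-6-(2-methylbut-3-yn-2-yloxy)phenyl]-2-methylpropan-1-one | CC(C)C(=O)c1c(O)c(C)c(OCOC)cc1OC(C)(C)C#C
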